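# Proposed synthesis of methyl (3R,4S,5R)-3-acetoxy-5-{[(2R)-2-methylbutanoyl]oxy}-4-(propanoyloxy)cyclohex-1-ene-1-carboxylate (19)

PMB = 4-methoxybenzyl. Ring atoms carry the shikimate numbering throughout.

## The problem

Compound 19 is a single carbocycle: a cyclohex-1-ene with the methyl ester on C1, a CH2 group at C6 and three contiguous oxygenated stereocentres, C3 (R), C4 (S) and C5 (R). O3 and O4 are cis, O4 and O5 are trans, and a fourth, remote stereocentre sits in the (R)-2-methylbutanoyl group on O5. A synthesis has to build this ring with the C1=C2 double bond in a defined place, set the three ring centres in absolute terms, and put three different esters (acetyl on O3, propanoyl on O4, 2-methylbutanoyl on O5) on three neighbouring oxygens without scrambling. The side-chain centre cannot be controlled from the ring and must arrive intact with the acid. Among the ring centres, C3 can control C5, because a C3 hydroxyl beside a C5 ketone delivers hydride across the ring (1,3-trans), whereas the cis C3/C4 pair must come from the carbon–carbon bond formation. Several groups are fragile: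
- cis-vicinal esters on O3 and O4 change places under base as soon as one of the two oxygens is free;
- the α-centre of the 2-methylbutanoyl group can epimerise on harsh activation;
- any intermediate with a C5 ketone beside the C1=C2 enoate can lose water across C3/C4 and aromatise to a 3-hydroxybenzoate.

The feature that invites the key step is that C3 and C4 are adjacent carbinols flanked by the alkene carbon C2 and by C5. With C5 as a ketone and C3 as an aldehyde, C3–C4 is an aldol bond, and the (E)-configured C1=C2 bond already holds C3 and C6 on the same side so that the chain ends meet in a six-membered ring. The open-chain compound needed for this is a 2-ene-1,5-dicarbonyl system with an acidic C6 methylene, which condenses with primary amines to pyridinium salts, so the ring closure has to be catalysed without forming a C–N bond.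

## Retrosynthesis

**19 ⇒ 18 ⇒ 17 (O4–acyl, then O4–ether).** The O4–propanoyl bond is cut first, giving alcohol 18, and behind it stands the PMB ether 17. O4 is acylated last because it is the one oxygen that can travel as an ether from the first step; finishing at O3 or O5 would need an additional temporary group. The precursor differs from 19 only at O4. The forward steps must free O4 without base, since the O3 acetate is cis, and acylate it faster than that acetate can migrate.

**17 ⇒ 15 + 16 (O5–acyl).** The O5 ester bond is cut to alcohol 15 and (R)-2-methylbutanoic acid 16. In 15 the C5 hydroxyl is the only free one and already has the right configuration, so a simple coupling with retention suffices. The neighbouring option, inversion of a C5 epimer by SN2 esterification, would ask a weak, α-branched acid to displace at a hindered carbinol next to an allylic methylene. The forward reaction must not epimerise 16.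

**15 ⇒ 13 (C5–H and O3–acetyl together).** Both bonds are cut in one retro-Tishchenko step to the β-hydroxy ketone 13. The forward step reduces C5 with 1,3-trans delivery from O3 and leaves O3 as the acetate, so stereocontrol and oxygen differentiation come from the same event. Acetylating 13 first and reducing afterwards would pass through a β-acetoxy ketone that eliminates readily, and an external hydride has no reason to favour the 4,5-trans alcohol. The forward reaction needs O3 pseudo-axial so that the hemiacetal 14 can reach C5.

**13 ⇒ 11 (C3–C4, key step).** The ring is opened at the aldol bond to the achiral keto-enal 11; two stereocentres and the ring disappear together. Cuts at C1–C6, C2–C3 or C1=C2 all require an open-chain precursor that already carries the three ring centres, whereas this cut leaves a chain built from three small achiral pieces. The forward reaction must be a catalytic, enantioselective 6-enolendo aldol addition in which C4 (not C6) is the nucleophile, the new centres come out cis, and water is not lost. Because 11 would be consumed by amine catalysts as a pyridinium salt, the closure is planned through the C4 enol 12 under a chiral Brønsted acid, and 13 is reduced at once.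

**11 ⇒ 10 ⇒ 7 + 8 (C1=C2).** The aldehyde is masked as the dimethyl acetal 10 and the trisubstituted enoate is cut by olefination into phosphonate 7 and 2,2-dimethoxyacetaldehyde 8. This places the ester on C1, fixes C3 cis to C6 through the (E) geometry, and keeps the sensitive 2-ene-1,5-dicarbonyl unit latent until the step before ring closure. The forward step must be (E)-selective and must not let the new double bond migrate toward the ketone.

**7 ⇒ 4 + 5; 4 ⇒ 3 ⇒ 1 + 2 (C1–C6 and the C4–C6 unit).** The C1–C6 bond is cut to trimethyl phosphonoacetate 5 and bromoketone 4. The latter goes back through bromohydrin 3 to epibromohydrin 1 and 4-methoxybenzyl alcohol 2. All four pieces are achiral or racemic bulk chemicals; the forward steps need mono-alkylation of 5 and opening of 1 at its terminal carbon.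

## Roads not taken

**Alternative 1:** The cut is C1–C6. The precursor would be the sugar-derived bromo-enoate A1, which already holds C3, C4 and C5 and carries the (R)-2-methylbutanoate on O5. A nucleophilic trialkylphosphine adds to C2, the C1 carbanion displaces the primary bromide on C6 in a 6-exo-tet closure, and base expels the phosphine to restore C1=C2, giving the acetonide A2.
- Merits: all ring centres come from the chiral pool, the alkene position is unambiguous, and no aromatisable keto intermediate appears.
- Weak points: A1 needs a long carbohydrate sequence with the costly acid installed early; a secondary ester sits next to the alkylation site under phosphine and base; and after A2 the cis O3/O4 diol still has to be told apart for acetyl and propanoyl.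
- Comparison: this road is stereochemically safer than the chosen plan, whose two new centres rest on an unprecedented catalytic step. The chosen plan sets against it commodity achiral starting materials and the fact that O3, O4 and O5 are distinguished by oxidation state from the moment the ring forms.

**Alternative 2:** The cut is C2–C3. The precursor would be the aldehyde A3 with an (E)-β-iodoacrylate. A divalent chromium reagent with a catalytic nickel salt turns the vinyl iodide into a vinylchromium species that adds to the C3 aldehyde and closes the ring to A4, which has a free 3-hydroxyl and needs only acetylation.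
- Merits: the endgame is one step, against four after ring closure in the chosen plan; the closure type tolerates esters.
- Weak points: C3 is formed under substrate control next to an α-acyloxy centre, with no assurance of the cis outcome; the chromium alkoxide on O3 sits cis to the O4 propanoate and invites acyl migration; A3 is an epimerisable α-acyloxy aldehyde; the metal is used in excess; and A3 again needs a long chiral-pool preparation.
- Comparison: the chosen plan sets catalyst control of C3 and a five-step access to its cyclisation precursor against the shorter endgame of this road.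

**Alternative 3:** The cut is C1=C2. The lyxo-configured phosphonate A5, reacting as its open hydroxy-aldehyde, closes by intramolecular Horner–Wadsworth–Emmons olefination to the acetonide A6.
- Merits: this ring closure has the best precedent of all four plans, the alkene position is guaranteed, and A6 is a stable compound.
- Weak points: it is a chiral-pool route that still needs sugar degradation to reach A5; after A6 come esterification of O5 with 16, acetonide removal and regioselective distinction of O3 from O4.
- Comparison: in reliability this road is better than the chosen plan. The chosen plan sets against it a shorter sequence from achiral materials, absolute configuration from a catalyst (either enantiomer is available), and built-in oxygen differentiation. It also keeps this olefinative closure in reserve as the fallback for its key step.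

Key step: step 6

Assumption: the sense of induction of the chiral acid in step 6 cannot be predicted with certainty; one calibration run settles the choice of enantiomer.

## Route

Step 1
Reactants: 1 epibromohydrin (racemic 2-(bromomethyl)oxirane); 2 4-methoxybenzyl alcohol
Product: 3 1-bromo-3-[(4-methoxybenzyl)oxy]propan-2-ol (racemic)
Conditions: BF3·OEt2 (3 mol%), 1 in excess, CH2Cl2, −10 °C to rt
Reagents that add atoms: none
Why: Lewis acid-catalysed alcoholysis of a terminal epoxide; the alcohol 2 attacks the unsubstituted ring carbon of BF3-activated 1 in an SN2-like opening, as is usual for epihalohydrins, and the racemic carbinol centre is removed in step 2.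

Step 2
Reactants: 3 1-bromo-3-[(4-methoxybenzyl)oxy]propan-2-ol
Product: 4 1-bromo-3-[(4-methoxybenzyl)oxy]propan-2-one
Conditions: Dess–Martin periodinane (1.2 equiv), CH2Cl2, 0 °C to rt
Reagents that add atoms: none
Why: Dess–Martin oxidation of a secondary alcohol to the ketone under base-free conditions, which an α-bromo ketone and a PMB ether both tolerate.

Step 3
Reactants: 4 1-bromo-3-[(4-methoxybenzyl)oxy]propan-2-one; 5 trimethyl phosphonoacetate
Product: 7 methyl 2-(dimethoxyphosphoryl)-5-[(4-methoxybenzyl)oxy]-4-oxopentanoate (racemic), via sodium salt of trimethyl phosphonoacetate 6 (not isolated)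
Conditions: NaH (1.3 equiv), 5 (1.4 equiv), THF, 0 °C; then 4, 0 °C to rt
Reagents that add atoms: none
Why: SN2 alkylation of the phosphonate-stabilised carbanion 6 by an α-halo ketone, a strongly activated electrophile; the excess of 6 limits double alkylation, and the racemic centre at C1 becomes trigonal in step 4.

Step 4
Reactants: 7 methyl 2-(dimethoxyphosphoryl)-5-[(4-methoxybenzyl)oxy]-4-oxopentanoate; 8 2,2-dimethoxyacetaldehyde
Product: 10 methyl (2E)-4,4-dimethoxy-2-{3-[(4-methoxybenzyl)oxy]-2-oxopropyl}but-2-enoate, via sodium carbanion of the phosphonate 9 (not isolated)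
Conditions: NaH (1.0 equiv), THF, 0 °C; then anhydrous 8, −20 to 0 °C
Reagents that add atoms: none
Why: Horner–Wadsworth–Emmons olefination; carbanion 9 adds to the non-enolisable aldehyde 8 and syn-elimination of dimethyl phosphate gives the trisubstituted enoate, the reversible addition of an α-alkyl phosphonoacetate favouring the (E)-isomer in which the acetal carbon C3 is trans to the ester and cis to C6, as the ring closure requires.

Step 5
Reactants: 10 methyl (2E)-4,4-dimethoxy-2-{3-[(4-methoxybenzyl)oxy]-2-oxopropyl}but-2-enoate
Product: 11 methyl (2E)-2-{3-[(4-methoxybenzyl)oxy]-2-oxopropyl}-4-oxobut-2-enoate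
Conditions: p-toluenesulfonic acid monohydrate (5 mol%), acetone/H2O (20:1), 0 °C; concentrated cold and used at once
Reagents that add atoms: water, O
Why: acid-catalysed hydrolysis of an allylic, hence readily ionised, dimethyl acetal, fast enough at 0 °C to leave the PMB ether and the methyl ester alone; 11 is not purified because its C6 methylene is doubly activated.

Step 6
Reactants: 11 methyl (2E)-2-{3-[(4-methoxybenzyl)oxy]-2-oxopropyl}-4-oxobut-2-enoate
Product: 13 methyl (3R,4R)-3-hydroxy-4-[(4-methoxybenzyl)oxy]-5-oxocyclohex-1-ene-1-carboxylate, via C4=C5 (Z)-enol tautomer 12 (not isolated)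
Conditions: 3,3′-bis(2,4,6-triisopropylphenyl)-1,1′-binaphthyl-2,2′-diyl hydrogen phosphate (10 mol%, the enantiomer that gives the (3R,4R) aldol), toluene (0.02 M), 0 °C; cold filtration through a short silica pad, used at once
Reagents that add atoms: none
Why: Proposed new method: the chiral phosphoric acid should catalyse enolisation of the C5 ketone and, acting as a bifunctional acid, hold the enol 12 through its O–H and the C3 aldehyde through its carbonyl oxygen in one hydrogen-bonded array so that C4 adds to C3; the closest known reaction types are the chiral phosphoric acid-catalysed 6-enolendo aldol cyclisation of 1,5-diketones and the phosphoric acid-catalysed direct aldol addition of ketone enols to activated aldehydes. The ring closes in the 6-(enolendo)-exo-trig mode through a half-chair in which C1=C2 is already planar. C4 is controlled by the enol geometry: in the (Z)-enol the PMB ether is cis to the enol oxygen and ends pseudo-equatorial. C3 is controlled by the aldehyde face the catalyst presents: the phosphate bridge keeps the aldehyde oxygen gauche to C5 and therefore pseudo-axial, which gives the 3,4-cis product, and the 3,3′-aryl groups select one of the two mirror-image cis arrangements. The step needs regioselectivity (C4 against C6) and addition without loss of water. Enolisation toward C6 is faster but gives only a reversible dienol that cannot close a six-membered ring, and the (E)-alkene holds C3 and C6 cis so that C4 alone can reach C3. An acid is used because an amine catalyst would condense with this 2-ene-1,5-dicarbonyl unit to a pyridinium salt, and low temperature with high dilution should hold back aromatisation of 13 and intermolecular reaction.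

Step 7
Reactants: 13 methyl (3R,4R)-3-hydroxy-4-[(4-methoxybenzyl)oxy]-5-oxocyclohex-1-ene-1-carboxylate
Product: 15 methyl (3R,4S,5R)-3-acetoxy-5-hydroxy-4-[(4-methoxybenzyl)oxy]cyclohex-1-ene-1-carboxylate, via O3 hemiacetal of acetaldehyde 14 (not isolated)
Conditions: SmI2 (0.3 equiv) added to acetaldehyde (8 equiv) in THF at −10 °C until decolourised; then 13, −10 °C
Reagents that add atoms: acetaldehyde, CC=O
Why: Evans–Tishchenko reduction; trivalent samarium, formed from SmI2 and the aldehyde before 13 is added, binds hemiacetal 14 and the C5 carbonyl, and the hemiacetal C–H is transferred to C5 on the face that carries the pseudo-axial O3, so the new hydroxyl is trans to O3 (5R) and O3 is left as the acetate; this is the known 1,3-anti reduction of β-hydroxy ketones to diol monoesters.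

Step 8
Reactants: 15 methyl (3R,4S,5R)-3-acetoxy-5-hydroxy-4-[(4-methoxybenzyl)oxy]cyclohex-1-ene-1-carboxylate; 16 (R)-2-methylbutanoic acid
Product: 17 methyl (3R,4S,5R)-3-acetoxy-4-[(4-methoxybenzyl)oxy]-5-{[(2R)-2-methylbutanoyl]oxy}cyclohex-1-ene-1-carboxylate
Conditions: N,N′-dicyclohexylcarbodiimide (1.5 equiv), 4-(dimethylamino)pyridine (0.1 equiv), CH2Cl2, 0 °C to rt
Reagents that add atoms: none
Why: Steglich esterification of the only free hydroxyl with retention at C5; carbodiimide activation at 0 °C does not enolise the α-branched acid, so the (R) centre of 16 is carried over, and the 1,3-trans acetate on O3 cannot migrate to O5.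

Step 9
Reactants: 17 methyl (3R,4S,5R)-3-acetoxy-4-[(4-methoxybenzyl)oxy]-5-{[(2R)-2-methylbutanoyl]oxy}cyclohex-1-ene-1-carboxylate
Product: 18 methyl (3R,4S,5R)-3-acetoxy-4-hydroxy-5-{[(2R)-2-methylbutanoyl]oxy}cyclohex-1-ene-1-carboxylate
Conditions: DDQ (1.3 equiv), CH2Cl2/pH 7 phosphate buffer (10:1), 0 °C
Reagents that add atoms: none
Why: oxidative cleavage of the electron-rich PMB ether by DDQ followed by hydrolysis; esters, the enoate and the allylic acetate are inert, and the buffered, base-free medium keeps the O3 acetate from moving to the freed cis O4 hydroxyl.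

Step 10
Reactants: 18 methyl (3R,4S,5R)-3-acetoxy-4-hydroxy-5-{[(2R)-2-methylbutanoyl]oxy}cyclohex-1-ene-1-carboxylate
Product: 19 methyl (3R,4S,5R)-3-acetoxy-5-{[(2R)-2-methylbutanoyl]oxy}-4-(propanoyloxy)cyclohex-1-ene-1-carboxylate
Conditions: propanoic anhydride (2 equiv), pyridine (3 equiv), 4-(dimethylamino)pyridine (5 mol%), CH2Cl2, −20 to 0 °C
Reagents that add atoms: propanoic anhydride, CCC(=O)OC(=O)CC
Why: 4-(dimethylamino)pyridine-catalysed acyl transfer to the last free hydroxyl; at low temperature with excess anhydride acylation should outrun acetyl migration between O3 and O4, and no stereocentre is touched.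

## Compound list

1 | epibromohydrin, 2-(bromomethyl)oxirane (racemic) | BrCC1CO1 | starting material
2 | 4-methoxybenzyl alcohol | COc1ccc(CO)cc1 | starting material
3 | 1-bromo-3-[(4-methoxybenzyl)oxy]propan-2-ol (racemic) | COc1ccc(COCC(O)CBr)cc1 | intermediate
4 | 1-bromo-3-[(4-methoxybenzyl)oxy]propan-2-one | COc1ccc(COCC(=O)CBr)cc1 | intermediate
5 | trimethyl phosphonoacetate | COC(=O)CP(=O)(OC)OC | starting material
6 | sodium salt of trimethyl phosphonoacetate | [Na+].COC(=O)[CH-]P(=O)(OC)OC | intermediate (not isolated)
7 | methyl 2-(dimethoxyphosphoryl)-5-[(4-methoxybenzyl)oxy]-4-oxopentanoate (racemic) | COC(=O)C(CC(=O)COCc1ccc(OC)cc1)P(=O)(OC)OC | intermediate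
8 | 2,2-dimethoxyacetaldehyde | COC(OC)C=O | starting material
9 | sodium carbanion of phosphonate 7 | [Na+].COC(=O)[C-](CC(=O)COCc1ccc(OC)cc1)P(=O)(OC)OC | intermediate (not isolated)
10 | methyl (2E)-4,4-dimethoxy-2-{3-[(4-methoxybenzyl)oxy]-2-oxopropyl}but-2-enoate | COC(OC)/C=C(/C(=O)OC)\CC(=O)COCc1ccc(OC)cc1 | intermediate
11 | methyl (2E)-2-{3-[(4-methoxybenzyl)oxy]-2-oxopropyl}-4-oxobut-2-enoate | O=C/C=C(/C(=O)OC)\CC(=O)COCc1ccc(OC)cc1 | intermediate
12 | methyl (2E)-2-{(2Z)-2-hydroxy-3-[(4-methoxybenzyl)oxy]prop-2-en-1-yl}-4-oxobut-2-enoate (C4=C5 enol of 11) | O=C/C=C(/C(=O)OC)\C/C(O)=C/OCc1ccc(OC)cc1 | intermediate (not isolated)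
13 | methyl (3R,4R)-3-hydroxy-4-[(4-methoxybenzyl)oxy]-5-oxocyclohex-1-ene-1-carboxylate | COC(=O)C1=C[C@@H](O)[C@@H](OCc2ccc(OC)cc2)C(=O)C1 | intermediate
14 | methyl (3R,4R)-3-(1-hydroxyethoxy)-4-[(4-methoxybenzyl)oxy]-5-oxocyclohex-1-ene-1-carboxylate (drawn neutral; bound to trivalent samarium in the flask; hemiacetal carbon undefined) | COC(=O)C1=C[C@@H](OC(C)O)[C@@H](OCc2ccc(OC)cc2)C(=O)C1 | intermediate (not isolated)
15 | methyl (3R,4S,5R)-3-acetoxy-5-hydroxy-4-[(4-methoxybenzyl)oxy]cyclohex-1-ene-1-carboxylate | COc1ccc(CO[C@@H]2[C@H](OC(C)=O)C=C(C(=O)OC)C[C@H]2O)cc1 | intermediate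
16 | (R)-2-methylbutanoic acid | CC[C@@H](C)C(=O)O | starting material
17 | methyl (3R,4S,5R)-3-acetoxy-4-[(4-methoxybenzyl)oxy]-5-{[(2R)-2-methylbutanoyl]oxy}cyclohex-1-ene-1-carboxylate | COc1ccc(CO[C@@H]2[C@H](OC(C)=O)C=C(C(=O)OC)C[C@H]2OC(=O)[C@H](C)CC)cc1 | intermediate
18 | methyl (3R,4S,5R)-3-acetoxy-4-hydroxy-5-{[(2R)-2-methylbutanoyl]oxy}cyclohex-1-ene-1-carboxylate | O[C@@H]1[C@H](OC(C)=O)C=C(C(=O)OC)C[C@H]1OC(=O)[C@H](C)CC | intermediate
19 | methyl (3R,4S,5R)-3-acetoxy-5-{[(2R)-2-methylbutanoyl]oxy}-4-(propanoyloxy)cyclohex-1-ene-1-carboxylate | CCC(=O)O[C@@H]1[C@H](OC(C)=O)C=C(C(=O)OC)C[C@H]1OC(=O)[C@H](C)CC | target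

## Step count and risks

Total steps: 10. Longest linear sequence: 10 steps (from 1 and 2 to 19); 5, 8 and 16 enter as commercial materials.

**Step 6 (key step, proposed new method).** Four things may go wrong:
- enolisation toward C4 may be too slow for turnover at a temperature at which 13 survives;
- 13 may lose water and aromatise;
- 11 may drain away through its C6 dienol (alkene isomerisation, pyranol formation);
- facial or cis/trans selectivity may be poor, since no close precedent fixes either.

The fallback uses known chemistry and changes the order of bond formation: C3–C4 is made between two molecules and the ring is closed afterwards at C1=C2. It sets out from 7 and 8. A D-proline-catalysed anti-selective enamine aldol addition of the α-alkoxy ketone 7 to the non-enolisable aldehyde 8 (DMSO, rt; D-proline is the enantiomer expected by analogy with hydroxyacetone aldols) should give methyl (5R,6S)-2-(dimethoxyphosphoryl)-6-hydroxy-7,7-dimethoxy-5-[(4-methoxybenzyl)oxy]-4-oxoheptanoate F1. Evans–Tishchenko reduction under the conditions of step 7 should give methyl (4R,5S,6S)-6-acetoxy-2-(dimethoxyphosphoryl)-4-hydroxy-7,7-dimethoxy-5-[(4-methoxybenzyl)oxy]heptanoate F2. Mild acetal hydrolysis then gives methyl (4R,5S,6S)-6-acetoxy-2-(dimethoxyphosphoryl)-4-hydroxy-5-[(4-methoxybenzyl)oxy]-7-oxoheptanoate F3, in equilibrium with its lactol. Intramolecular Horner–Wadsworth–Emmons olefination (LiCl, N,N-diisopropylethylamine, MeCN) closes the ring. The fallback comes back to the route at 15 and never passes through 11 or 13.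

**Step 7.** The Lewis-acidic samarium catalyst may open 13 by retro-aldol or dehydrate it, and hydride transfer may stall if the ring does not hold O3 pseudo-axial over C5. The fallback sets out from 13. Evans–Saksena reduction with Me4NBH(OAc)3 in AcOH/MeCN at −30 °C should give methyl (3R,4S,5R)-3,5-dihydroxy-4-[(4-methoxybenzyl)oxy]cyclohex-1-ene-1-carboxylate F4. Anhydrous DDQ should then turn the PMB ether into the cis-fused acetal methyl 3,4-O-(4-methoxybenzylidene)shikimate F5. Steglich esterification with 16 gives methyl 3,4-O-(4-methoxybenzylidene)-5-O-[(2R)-2-methylbutanoyl]shikimate F6, and aqueous acetic acid frees the diol methyl 5-O-[(2R)-2-methylbutanoyl]shikimate F7. Trimethyl orthoacetate with catalytic camphorsulfonic acid gives the orthoester methyl 3,4-O-(1-methoxyethylidene)-5-O-[(2R)-2-methylbutanoyl]shikimate F8, whose mild acid hydrolysis opens to the pseudo-axial O3 acetate. The fallback comes back to the route at 18.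

**Step 4.** (E)-Selectivity may erode, and base may move the new double bond into conjugation with the ketone by deprotonation at C6 of 10. The fallback sets out from 4. Alkylation of methyl (triphenylphosphoranylidene)acetate (two equivalents, the second serving as base) gives the stabilised ylide methyl 5-[(4-methoxybenzyl)oxy]-4-oxo-2-(triphenyl-λ5-phosphanylidene)pentanoate F9. A base-free Wittig reaction with 8 then comes back to the route at 10.

**Step 1.** The Lewis acid may ionise 2 to a benzylic cation (self-etherification) or oligomerise 1. The fallback sets out from 1 and 2. Etherification under basic conditions (NaH, THF) gives 2-{[(4-methoxybenzyl)oxy]methyl}oxirane F10, and opening of the epoxide with LiBr/AcOH comes back to the route at 3.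

## Further compounds

F1 | step 6 | methyl (5R,6S)-2-(dimethoxyphosphoryl)-6-hydroxy-7,7-dimethoxy-5-[(4-methoxybenzyl)oxy]-4-oxoheptanoate (C2 undefined) | COC(=O)C(CC(=O)[C@H](OCc1ccc(OC)cc1)[C@H](O)C(OC)OC)P(=O)(OC)OC
F2 | step 6 | methyl (4R,5S,6S)-6-acetoxy-2-(dimethoxyphosphoryl)-4-hydroxy-7,7-dimethoxy-5-[(4-methoxybenzyl)oxy]heptanoate (C2 undefined) | COC(=O)C(C[C@@H](O)[C@H](OCc1ccc(OC)cc1)[C@H](OC(C)=O)C(OC)OC)P(=O)(OC)OC
F3 | step 6 | methyl (4R,5S,6S)-6-acetoxy-2-(dimethoxyphosphoryl)-4-hydroxy-5-[(4-methoxybenzyl)oxy]-7-oxoheptanoate (C2 undefined; open form of the lactol) | COC(=O)C(C[C@@H](O)[C@H](OCc1ccc(OC)cc1)[C@H](OC(C)=O)C=O)P(=O)(OC)OC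
F4 | step 7 | methyl (3R,4S,5R)-3,5-dihydroxy-4-[(4-methoxybenzyl)oxy]cyclohex-1-ene-1-carboxylate | COc1ccc(CO[C@@H]2[C@H](O)C=C(C(=O)OC)C[C@H]2O)cc1
F5 | step 7 | methyl 3,4-O-(4-methoxybenzylidene)shikimate (acetal carbon undefined) | COC(=O)C1=C[C@@H](OC2c3ccc(OC)cc3)[C@@H](O2)[C@H](O)C1
F6 | step 7 | methyl 3,4-O-(4-methoxybenzylidene)-5-O-[(2R)-2-methylbutanoyl]shikimate (acetal carbon undefined) | COC(=O)C1=C[C@@H](OC2c3ccc(OC)cc3)[C@@H](O2)[C@H](OC(=O)[C@H](C)CC)C1
F7 | step 7 | methyl 5-O-[(2R)-2-methylbutanoyl]shikimate, methyl (3R,4R,5R)-3,4-dihydroxy-5-{[(2R)-2-methylbutanoyl]oxy}cyclohex-1-ene-1-carboxylate | COC(=O)C1=C[C@@H](O)[C@@H](O)[C@H](OC(=O)[C@H](C)CC)C1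
F8 | step 7 | methyl 3,4-O-(1-methoxyethylidene)-5-O-[(2R)-2-methylbutanoyl]shikimate (orthoester carbon undefined) | COC(=O)C1=C[C@@H](OC2(C)OC)[C@@H](O2)[C@H](OC(=O)[C@H](C)CC)C1
F9 | step 4 | methyl 5-[(4-methoxybenzyl)oxy]-4-oxo-2-(triphenyl-λ5-phosphanylidene)pentanoate | COC(=O)C(CC(=O)COCc1ccc(OC)cc1)=P(c1ccccc1)(c1ccccc1)c1ccccc1
F10 | step 1 | 2-{[(4-methoxybenzyl)oxy]methyl}oxirane (racemic) | COc1ccc(COCC2CO2)cc1
A1 | alternative 1 | methyl (2E)-7-bromo-4,5-O-isopropylidene-6-O-[(2R)-2-methylbutanoyl]hept-2-enoate, lyxo series (heptenoate C4, C5, C6 = ring C3, C4, C5) | COC(=O)/C=C/[C@@H](OC1(C)C)[C@@H](O1)[C@H](OC(=O)[C@H](C)CC)CBr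
A2 | alternative 1 | methyl 3,4-O-isopropylidene-5-O-[(2R)-2-methylbutanoyl]shikimate | COC(=O)C1=C[C@@H](OC2(C)C)[C@@H](O2)[C@H](OC(=O)[C@H](C)CC)C1
A3 | alternative 2 | methyl (2E)-2-(iodomethylidene)-4-{[(2R)-2-methylbutanoyl]oxy}-6-oxo-5-(propanoyloxy)hexanoate (hexanoate C4, C5 = ring C5, C4, configured as in 19) | O=C[C@@H](OC(=O)CC)[C@H](OC(=O)[C@H](C)CC)C/C(C(=O)OC)=C\I
A4 | alternative 2 | methyl 5-O-[(2R)-2-methylbutanoyl]-4-O-propanoylshikimate | COC(=O)C1=C[C@@H](O)[C@@H](OC(=O)CC)[C@H](OC(=O)[C@H](C)CC)C1
A5 | alternative 3 | methyl 2-(dimethoxyphosphoryl)-4-hydroxy-5,6-O-isopropylidene-7-oxoheptanoate, lyxo series (open form of the lactol; C2 undefined) | O=C[C@@H](OC1(C)C)[C@@H](O1)[C@H](O)CC(C(=O)OC)P(=O)(OC)OC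
A6 | alternative 3 | methyl 3,4-O-isopropylideneshikimate | COC(=O)C1=C[C@@H](OC2(C)C)[C@@H](O2)[C@H](O)C1
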